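**Plan**
Locants: ring C1 (angeloyloxy), C2 (side chain), C3, C4 (acetoxy), C5 (methyl), C6; side chain C1'–C7' (C2' methine, C4' acetoxy); they are kept for the same atoms in every intermediate.
Cuts: the C1–O angelate ester; then the ring is contracted by taking C6 out of the C1–C6 bond, so that a C1 ketone becomes a cyclopentanone whose quaternary α-carbon C5 carries CH3 and CH2I (C6); then C4'–C5', C2–C2' and C5–C6.
Enabling feature: C6 is a CH2 between the oxygenated C1 and the methyl-bearing C5, which is next to the oxygenated C4. The C1/C4 1,4-dioxygen pattern is thus a 2-methylcyclopentane-1,3-dione with one carbon inserted, and a C6 radical on C5 can shift the C1 acyl bond onto itself.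
Forward: dione + formaldehyde, iodide, enzymatic desymmetrization and acetylation; the side chain is built at the only enolizable carbon (C2); the radical ring expansion then makes the cyclohexanone; ketone reduction and angeloylation finish.
Stereochemistry: C4 from a ketoreductase; C2 relayed from C4; C2' from an imidazolidinone catalyst; C4' from an oxazaborolidine; C5 in the key step (hydrogen transfer anti to the C4 acetate); C1 by axial hydride delivery.
No protecting groups are used: both acetates are target functionality, and the helpers (iodine, the quaternary centre) are consumed in the key step.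

Key step: step 11

Assumption: a panel ketoreductase with the stated selectivity for dione 4 is available; only its face selectivity at the carbinol carbon is essential, because the quaternary centre is erased in step 11.

**Step 1**
Reactants: 1 2-methylcyclopentane-1,3-dione; 2 formaldehyde
Product: 3 2-(hydroxymethyl)-2-methylcyclopentane-1,3-dione
Conditions: 37% aq. CH2O, H2O, 25 °C
Reagents that add atoms: none
Why: Aldol addition (hydroxymethylation) of the acidic 2-substituted 1,3-dione at C5 should need no added base and creates the quaternary carbon that later is the migration origin; the product is achiral.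

**Step 2**
Reactants: 3 2-(hydroxymethyl)-2-methylcyclopentane-1,3-dione
Product: 4 2-(iodomethyl)-2-methylcyclopentane-1,3-dione
Conditions: PPh3, I2, imidazole, toluene, 80 °C
Reagents that add atoms: iodine, II
Why: Garegg–Samuelsson (Appel-type) iodination, in which iodide displaces the alkoxyphosphonium group at the neopentyl carbon on heating under conditions that should not trigger retro-aldol loss of formaldehyde; no stereocentre is involved.

**Step 3**
Reactants: 4 2-(iodomethyl)-2-methylcyclopentane-1,3-dione
Product: 5 (2R,3R)-3-hydroxy-2-(iodomethyl)-2-methylcyclopentan-1-one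
Conditions: ketoreductase (panel-selected), NADP+ (cat.), i-PrOH, phosphate buffer pH 7.0, DMSO (5% v/v), 30 °C
Reagents that add atoms: none
Why: Enzymatic desymmetrization by a ketoreductase: hydride from NADPH goes to one face of one of the two enantiotopic carbonyls, which sets C4 (R) and the quaternary C5 (R, hydroxyl cis to CH2I) in one event, a choice between enantiotopic ketones that small hydride reagents do not make.

**Step 4**
Reactants: 5 (2R,3R)-3-hydroxy-2-(iodomethyl)-2-methylcyclopentan-1-one
Product: 6 (1R,2R)-2-(iodomethyl)-2-methyl-3-oxocyclopentyl acetate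
Conditions: Ac2O, pyridine, DMAP (cat.), CH2Cl2, 0 °C to 25 °C
Reagents that add atoms: acetic anhydride, CC(=O)OC(C)=O
Why: DMAP-catalysed acylation installs the C4 acetate of the target early, avoids an alkoxide that could close an oxetane onto the cis CH2I, and leaves both stereocentres untouched.

**Step 5**
Reactants: 6 (1R,2R)-2-(iodomethyl)-2-methyl-3-oxocyclopentyl acetate
Product: 7 (1R,2R)-2-(iodomethyl)-2-methyl-3-[(trimethylsilyl)oxy]cyclopent-3-en-1-yl acetate
Conditions: TMSOTf, Et3N, CH2Cl2, 0 °C
Reagents that add atoms: trimethylsilyl trifluoromethanesulfonate, C[Si](C)(C)OS(=O)(=O)C(F)(F)F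
Why: Soft enolization to the silyl enol ether; C5 is quaternary, so the enol double bond can form only toward C2 and a single regioisomer should result.

**Step 6**
Reactants: 7 (1R,2R)-2-(iodomethyl)-2-methyl-3-[(trimethylsilyl)oxy]cyclopent-3-en-1-yl acetate; 8 (E)-but-2-enal
Product: 9 (1R,2R,4S)-2-(iodomethyl)-2-methyl-3-oxo-4-[(2R)-4-oxobutan-2-yl]cyclopentyl acetate
Conditions: (2S,5S)-5-benzyl-2-tert-butyl-3-methylimidazolidin-4-one (20 mol%), 2,4-dinitrobenzoic acid (20 mol%), t-BuOH/i-PrOH, H2O (2 equiv), −20 °C
Reagents that add atoms: none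
Why: Iminium-catalysed Mukaiyama–Michael addition: the imidazolidinone shields one face of the (E)-iminium ion of 8 and should set C2' (R) under catalyst control, while the enol ether reacts at C2 on the face opposite to the C4 acetate and the CH2I group, which sets C2 (S) under substrate control.

**Step 7**
Reactants: 9 (1R,2R,4S)-2-(iodomethyl)-2-methyl-3-oxo-4-[(2R)-4-oxobutan-2-yl]cyclopentyl acetate; 10 (2-methylprop-1-en-1-yl)magnesium bromide
Product: 11 (1R,2R,4S)-4-[(2R)-4-hydroxy-6-methylhept-5-en-2-yl]-2-(iodomethyl)-2-methyl-3-oxocyclopentyl acetate (both C4' epimers)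
Conditions: THF, −78 °C; then H2O
Reagents that add atoms: none
Why: Grignard 1,2-addition at low temperature should be chemoselective for the aldehyde over the hindered ketone, the acetate and the neopentyl iodide; C4' forms without control, which is harmless because it is oxidized in step 8.

**Step 8**
Reactants: 11 (1R,2R,4S)-4-[(2R)-4-hydroxy-6-methylhept-5-en-2-yl]-2-(iodomethyl)-2-methyl-3-oxocyclopentyl acetate (both C4' epimers)
Product: 12 (1R,2R,4S)-2-(iodomethyl)-2-methyl-4-[(2R)-6-methyl-4-oxohept-5-en-2-yl]-3-oxocyclopentyl acetate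
Conditions: Dess–Martin periodinane, CH2Cl2, 25 °C
Reagents that add atoms: none
Why: Dess–Martin oxidation of the allylic alcohol to the enone converges both C4' epimers under conditions that should not epimerize C2.

**Step 9**
Reactants: 12 (1R,2R,4S)-2-(iodomethyl)-2-methyl-4-[(2R)-6-methyl-4-oxohept-5-en-2-yl]-3-oxocyclopentyl acetate
Product: 13 (1R,2R,4S)-4-[(2R,4R)-4-hydroxy-6-methylhept-5-en-2-yl]-2-(iodomethyl)-2-methyl-3-oxocyclopentyl acetate
Conditions: (S)-2-methyl-CBS-oxazaborolidine (15 mol%), catecholborane, toluene, −78 °C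
Reagents that add atoms: none
Why: Corey–Bakshi–Shibata reduction: with the (S)-oxazaborolidine the alkenyl group acts as the large substituent, so hydride delivery should give the (R)-allylic alcohol at C4' under reagent control, while the hindered ring ketone reacts far more slowly.

**Step 10**
Reactants: 13 (1R,2R,4S)-4-[(2R,4R)-4-hydroxy-6-methylhept-5-en-2-yl]-2-(iodomethyl)-2-methyl-3-oxocyclopentyl acetate
Product: 14 (1R,2R,4S)-4-[(2R,4R)-4-(acetyloxy)-6-methylhept-5-en-2-yl]-2-(iodomethyl)-2-methyl-3-oxocyclopentyl acetate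
Conditions: Ac2O, pyridine, DMAP (cat.), CH2Cl2, 0 °C to 25 °C
Reagents that add atoms: acetic anhydride, CC(=O)OC(C)=O
Why: DMAP-catalysed acetylation installs the second acetate of the target; no stereocentre changes.

**Step 11**
Reactants: 14 (1R,2R,4S)-4-[(2R,4R)-4-(acetyloxy)-6-methylhept-5-en-2-yl]-2-(iodomethyl)-2-methyl-3-oxocyclopentyl acetate
Product: 18 (1R,2S,5S)-5-[(2R,4R)-4-(acetyloxy)-6-methylhept-5-en-2-yl]-2-methyl-4-oxocyclohexyl acetate, via primary alkyl radical 15 (not isolated), via cyclopropyloxyl radical 16 (not isolated), via tertiary alkyl radical 17 (not isolated)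
Conditions: Bu3SnH (syringe pump), AIBN (cat.), benzene (0.01 M), 80 °C
Reagents that add atoms: none
Why: Bu3Sn• abstracts iodine from 14 to give primary radical 15, which adds 3-exo-trig to the adjacent C1 carbonyl carbon to give cyclopropyloxyl radical 16; β-scission of the shared C1–C5 bond then re-forms the C1 carbonyl inside a six-membered ring and leaves tertiary radical 17 at C5, a net 1,2-acyl shift driven by the change from a primary to a tertiary radical and by release of cyclopropane strain. The closest known reaction type is the Dowd–Beckwith ring expansion of 2-(halomethyl)cycloalkanones, together with the 1,2-acyl migration of β-keto alkyl radicals that end as tertiary radicals. The only ring closed is the transient cyclopropane (3-exo-trig onto C=O); the cyclohexanone arises by ring-opening β-scission, not by a closure. The one new stereocentre, C5, is set when Bu3SnH transfers hydrogen to 17: A(1,2) strain with the C5 methyl should hold the C4 acetate pseudoaxial (the C2 side chain is then equatorial), and hydrogen enters axially, anti to that acetate, so the methyl ends equatorial and cis to the acetate; the configuration of the old quaternary carbon is erased and does not matter. The step needs regioselectivity (only the C1–C5 bond may migrate), secured because C5 carries the CH2 radical and has a single carbonyl neighbour, and chemoselectivity for rearrangement over direct reduction of 15, secured by the fast acyl shift and a low stationary stannane concentration; the remote trisubstituted alkene and the acetates should not be touched.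

**Step 12**
Reactants: 18 (1R,2S,5S)-5-[(2R,4R)-4-(acetyloxy)-6-methylhept-5-en-2-yl]-2-methyl-4-oxocyclohexyl acetate
Product: 19 (1R,2S,4R,5S)-5-[(2R,4R)-4-(acetyloxy)-6-methylhept-5-en-2-yl]-4-hydroxy-2-methylcyclohexyl acetate
Conditions: NaBH4, CeCl3·7H2O, MeOH, −78 °C
Reagents that add atoms: none
Why: Luche-type reduction: the small borohydride should attack the cyclohexanone axially, on the face syn to the axial hydrogens at C3 and C5, which gives the equatorial C1 alcohol (R), trans to the equatorial side chain; the esters are inert at this temperature.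

**Step 13**
Reactants: 19 (1R,2S,4R,5S)-5-[(2R,4R)-4-(acetyloxy)-6-methylhept-5-en-2-yl]-4-hydroxy-2-methylcyclohexyl acetate; 20 angelic acid
Product: 22 (1R,2S,4R,5S)-4-(acetyloxy)-2-[(2R,4R)-4-(acetyloxy)-6-methylhept-5-en-2-yl]-5-methylcyclohexyl (2Z)-2-methylbut-2-enoate, via mixed anhydride 21 (not isolated)
Conditions: 20, 2,4,6-trichlorobenzoyl chloride, Et3N, toluene, 25 °C; then 19, toluene, 80 °C
Reagents that add atoms: none
Why: Yamaguchi-type esterification through the mixed anhydride: the alcohol attacks the less hindered angeloyl carbonyl, and leaving out a nucleophilic amine catalyst avoids conjugate addition–elimination, so the Z geometry of the bought acid should be kept; C1 retains its configuration.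

**Compound list** (locants inside systematic names are the IUPAC ones)
1 | 2-methylcyclopentane-1,3-dione | CC1C(=O)CCC1=O | starting material
2 | formaldehyde | C=O | starting material
3 | 2-(hydroxymethyl)-2-methylcyclopentane-1,3-dione | CC1(CO)C(=O)CCC1=O | intermediate
4 | 2-(iodomethyl)-2-methylcyclopentane-1,3-dione | CC1(CI)C(=O)CCC1=O | intermediate
5 | (2R,3R)-3-hydroxy-2-(iodomethyl)-2-methylcyclopentan-1-one | O=C1[C@](C)(CI)[C@H](O)CC1 | intermediate
6 | (1R,2R)-2-(iodomethyl)-2-methyl-3-oxocyclopentyl acetate | O=C1[C@](C)(CI)[C@H](OC(C)=O)CC1 | intermediate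
7 | (1R,2R)-2-(iodomethyl)-2-methyl-3-[(trimethylsilyl)oxy]cyclopent-3-en-1-yl acetate | C[Si](C)(C)OC1=CC[C@@H](OC(C)=O)[C@@]1(C)CI | intermediate
8 | (E)-but-2-enal (crotonaldehyde) | C/C=C/C=O | starting material
9 | (1R,2R,4S)-2-(iodomethyl)-2-methyl-3-oxo-4-[(2R)-4-oxobutan-2-yl]cyclopentyl acetate | O=C1[C@](C)(CI)[C@H](OC(C)=O)C[C@H]1[C@H](C)CC=O | intermediate
10 | (2-methylprop-1-en-1-yl)magnesium bromide | CC(C)=C[Mg]Br | starting material
11 | (1R,2R,4S)-4-[(2R)-4-hydroxy-6-methylhept-5-en-2-yl]-2-(iodomethyl)-2-methyl-3-oxocyclopentyl acetate (both C4' epimers) | O=C1[C@](C)(CI)[C@H](OC(C)=O)C[C@H]1[C@H](C)CC(O)C=C(C)C | intermediate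
12 | (1R,2R,4S)-2-(iodomethyl)-2-methyl-4-[(2R)-6-methyl-4-oxohept-5-en-2-yl]-3-oxocyclopentyl acetate | O=C1[C@](C)(CI)[C@H](OC(C)=O)C[C@H]1[C@H](C)CC(=O)C=C(C)C | intermediate
13 | (1R,2R,4S)-4-[(2R,4R)-4-hydroxy-6-methylhept-5-en-2-yl]-2-(iodomethyl)-2-methyl-3-oxocyclopentyl acetate | O=C1[C@](C)(CI)[C@H](OC(C)=O)C[C@H]1[C@H](C)C[C@H](C=C(C)C)O | intermediate
14 | (1R,2R,4S)-4-[(2R,4R)-4-(acetyloxy)-6-methylhept-5-en-2-yl]-2-(iodomethyl)-2-methyl-3-oxocyclopentyl acetate | O=C1[C@](C)(CI)[C@H](OC(C)=O)C[C@H]1[C@H](C)C[C@H](C=C(C)C)OC(C)=O | intermediate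
15 | primary alkyl radical (14 with iodine removed, radical on the exocyclic CH2) | O=C1[C@](C)([CH2])[C@H](OC(C)=O)C[C@H]1[C@H](C)C[C@H](C=C(C)C)OC(C)=O | intermediate
16 | cyclopropyloxyl radical (bicyclo[3.1.0]hexan-1-oxyl, cyclopropane cis to the ring acetate) | [O][C@@]12C[C@]1(C)[C@H](OC(C)=O)C[C@H]2[C@H](C)C[C@H](C=C(C)C)OC(C)=O | intermediate
17 | tertiary alkyl radical (ring-expanded cyclohexanone, radical at the methyl-bearing carbon) | O=C1C[C](C)[C@H](OC(C)=O)C[C@H]1[C@H](C)C[C@H](C=C(C)C)OC(C)=O | intermediate
18 | (1R,2S,5S)-5-[(2R,4R)-4-(acetyloxy)-6-methylhept-5-en-2-yl]-2-methyl-4-oxocyclohexyl acetate | O=C1C[C@H](C)[C@H](OC(C)=O)C[C@H]1[C@H](C)C[C@H](C=C(C)C)OC(C)=O | intermediate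
19 | (1R,2S,4R,5S)-5-[(2R,4R)-4-(acetyloxy)-6-methylhept-5-en-2-yl]-4-hydroxy-2-methylcyclohexyl acetate | O[C@@H]1C[C@H](C)[C@H](OC(C)=O)C[C@H]1[C@H](C)C[C@H](C=C(C)C)OC(C)=O | intermediate
20 | angelic acid, (2Z)-2-methylbut-2-enoic acid | C/C=C(/C)C(=O)O | starting material
21 | (2Z)-2-methylbut-2-enoic 2,4,6-trichlorobenzoic anhydride | C/C=C(/C)C(=O)OC(=O)c1c(Cl)cc(Cl)cc1Cl | intermediate
22 | (1R,2S,4R,5S)-4-(acetyloxy)-2-[(2R,4R)-4-(acetyloxy)-6-methylhept-5-en-2-yl]-5-methylcyclohexyl (2Z)-2-methylbut-2-enoate | C/C=C(/C)C(=O)O[C@@H]1C[C@H](C)[C@H](OC(C)=O)C[C@H]1[C@H](C)C[C@H](C=C(C)C)OC(C)=O | target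

**Totals**
Total step count: 13. Longest linear sequence: 13 steps (1 to 22).

**Steps most likely to fail**

Step 11. Hydrogen transfer to the primary radical may outrun the acyl shift and leave the ring unexpanded, or hydrogen delivery to the tertiary radical may not be face-selective. The fallback sets out from 14 and comes back at 18. SmI2 in THF (−78 °C to 0 °C) should close the iodomethyl ketone by intramolecular Barbier addition to (1R,2R,4S,5R)-4-[(2R,4R)-4-(acetyloxy)-6-methylhept-5-en-2-yl]-5-hydroxy-1-methylbicyclo[3.1.0]hexan-2-yl acetate F1. FeCl3 in DMF at 0 °C should open the internal cyclopropane bond oxidatively (Saegusa-type ring expansion) to (1R,5S)-5-[(2R,4R)-4-(acetyloxy)-6-methylhept-5-en-2-yl]-2-chloro-2-methyl-4-oxocyclohexyl acetate F2. NaOAc in MeOH should eliminate HCl to (1R,5S)-5-[(2R,4R)-4-(acetyloxy)-6-methylhept-5-en-2-yl]-2-methyl-4-oxocyclohex-2-en-1-yl acetate F3. Conjugate reduction with [(Ph3P)CuH]6 in wet benzene should then deliver hydride to C5 anti to the C4 acetate and give 18.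

Step 6. Protonation may remove the silyl group before the C–C bond forms, or the iminium ion may approach the ring carbon without face discrimination. The fallback sets out from 7 and comes back at 9. Branch-selective allylic alkylation of 7 with (E)-but-2-en-1-yl methyl carbonate under [Ir(cod)Cl]2, a binaphthol-derived N,N-bis(1-phenylethyl)phosphoramidite (enantiomer chosen for R at C2'), CsF and ZnF2 in DME should give (1R,2R,4S)-4-[(2R)-but-3-en-2-yl]-2-(iodomethyl)-2-methyl-3-oxocyclopentyl acetate F4, with C2' set by the ligand. Hydroboration with 9-BBN and oxidation with NaBO3·4H2O should give (1R,2R,4S)-4-[(2R)-4-hydroxybutan-2-yl]-2-(iodomethyl)-2-methyl-3-oxocyclopentyl acetate F5. Dess–Martin oxidation then gives 9.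

Step 12. Hydride may be delivered to both faces of the ketone, with equatorial attack competing and giving a mixture at C1. The fallback sets out from 18 and comes back at 22. LiB(s-Bu)3H in THF at −78 °C attacks equatorially and should give only (1R,2S,4S,5S)-5-[(2R,4R)-4-(acetyloxy)-6-methylhept-5-en-2-yl]-4-hydroxy-2-methylcyclohexyl acetate F6, the axial alcohol. Mitsunobu esterification with angelic acid (PPh3, DIAD, toluene, 0 °C) then inverts C1 and gives 22 directly.

**Further compounds**
F1 | step 11 | (1R,2R,4S,5R)-4-[(2R,4R)-4-(acetyloxy)-6-methylhept-5-en-2-yl]-5-hydroxy-1-methylbicyclo[3.1.0]hexan-2-yl acetate | O[C@@]12C[C@]1(C)[C@H](OC(C)=O)C[C@H]2[C@H](C)C[C@H](C=C(C)C)OC(C)=O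
F2 | step 11 | (1R,5S)-5-[(2R,4R)-4-(acetyloxy)-6-methylhept-5-en-2-yl]-2-chloro-2-methyl-4-oxocyclohexyl acetate (either configuration at the chlorine-bearing carbon) | O=C1CC(C)(Cl)[C@H](OC(C)=O)C[C@H]1[C@H](C)C[C@H](C=C(C)C)OC(C)=O
F3 | step 11 | (1R,5S)-5-[(2R,4R)-4-(acetyloxy)-6-methylhept-5-en-2-yl]-2-methyl-4-oxocyclohex-2-en-1-yl acetate | O=C1C=C(C)[C@H](OC(C)=O)C[C@H]1[C@H](C)C[C@H](C=C(C)C)OC(C)=O
F4 | step 6 | (1R,2R,4S)-4-[(2R)-but-3-en-2-yl]-2-(iodomethyl)-2-methyl-3-oxocyclopentyl acetate | O=C1[C@](C)(CI)[C@H](OC(C)=O)C[C@H]1[C@H](C)C=C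
F5 | step 6 | (1R,2R,4S)-4-[(2R)-4-hydroxybutan-2-yl]-2-(iodomethyl)-2-methyl-3-oxocyclopentyl acetate | O=C1[C@](C)(CI)[C@H](OC(C)=O)C[C@H]1[C@H](C)CCO
F6 | step 12 | (1R,2S,4S,5S)-5-[(2R,4R)-4-(acetyloxy)-6-methylhept-5-en-2-yl]-4-hydroxy-2-methylcyclohexyl acetate | O[C@H]1C[C@H](C)[C@H](OC(C)=O)C[C@H]1[C@H](C)C[C@H](C=C(C)C)OC(C)=O
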